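**Plan**

- Retrosynthesis: the C6–O ester bond and the diene double bonds C14=C15 and C12=C13 are cut first, back to a 12-silyloxy-13,14,15,16-tetranorlabdane-6α,8α-diol. Then C-7 is excised from ring B (bonds C6–C7 and C7–C8, with a C6–C8 bond in return), then C9–C10 (Nazarov) and C6–C8 (alkenyllithium + aldehyde).
- Enabling feature: ring B (C5–C6–C7–C8–C9–C10) has its only CH2, C-7, between the oxygenated C-6 and the methyl carbinol C-8. C6(=O)–C7H2–C8(OH)CH3 is the pattern left by oxidative scission of the internal bond of a 1-silyloxybicyclo[3.1.0]hexane whose cyclopropane is C6–C7–C8 and whose five-membered ring is C5–C6–C8–C9–C10.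
- Forward: ring A comes with β-cyclocitral; the B-nor five-membered ring is closed by a reductive Nazarov cyclisation; C-7 is added by cyclopropanation and ring B arises by aerobic ring expansion, which also installs the C-6 carbonyl and the C-8 hydroxyl; C-6 reduction, angelate and the diene (two Wittig reactions) follow.
- Stereochemistry: C-9/C-10 relative configuration from conrotation of the (E)-dienone, absolute configuration from a chiral counteranion; C-5 by α-face protonation; C-8 by O2 capture anti to the axial C-10 methyl; C-6 by thermodynamically controlled dissolving-metal reduction; 12E from a stabilised ylide; the Z ester from angelic acid.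

Key step: step 8

Remark (assumption): labdane numbering of the target is used for all intermediates (α = face opposite the C-10 methyl); the sense of induction of the chiral acid in step 5 cannot be predicted with certainty, so it is to be established in a pilot run.

**Route**

Step 1
Reactants: 1 pent-3-yn-1-ol
Product: 2 triisopropyl(pent-3-yn-1-yloxy)silane
Conditions: TIPSCl, imidazole, DMF, rt
Reagents that add atoms: chlorotriisopropylsilane, CC(C)[Si](Cl)(C(C)C)C(C)C
Why: Standard silylation of a primary alcohol; the TIPS ether is chosen because it should survive organolithium, Lewis acid, zinc carbenoid, aerobic and Li/NH3 conditions.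

Step 2
Reactants: 2 triisopropyl(pent-3-yn-1-yloxy)silane
Product: 4 (E)-(4-iodopent-3-en-1-yloxy)triisopropylsilane, via alkenylzirconocene chloride 3 (not isolated)
Conditions: Cp2Zr(H)Cl (2 equiv), THF, rt → 50 °C; then I2, 0 °C
Reagents that add atoms: iodine, II
Why: syn-Hydrozirconation of the internal alkyne; with excess hydride the metal should equilibrate to the less hindered methyl-bearing carbon, and iodinolysis with retention gives the (E)-iodoalkene.

Step 3
Reactants: 4 (E)-(4-iodopent-3-en-1-yloxy)triisopropylsilane; 5 β-cyclocitral (2,6,6-trimethylcyclohex-1-ene-1-carbaldehyde)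
Product: 7 (E)-2-methyl-5-(triisopropylsilyloxy)-1-(2,6,6-trimethylcyclohex-1-en-1-yl)pent-2-en-1-ol (carbinol centre racemic), via alkenyllithium 6 (not isolated)
Conditions: t-BuLi (2.1 equiv), Et2O, −78 °C; then 5, −78 → 0 °C; H2O
Reagents that add atoms: none
Why: Iodine–lithium exchange with retention of alkene geometry followed by 1,2-addition to the hindered enal; the new carbinol centre is removed in step 4.

Step 4
Reactants: 7 bis-allylic alcohol
Product: 8 (E)-2-methyl-5-(triisopropylsilyloxy)-1-(2,6,6-trimethylcyclohex-1-en-1-yl)pent-2-en-1-one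
Conditions: DMP, pyridine, CH2Cl2, 0 °C → rt
Reagents that add atoms: none
Why: Periodinane oxidation of the bis-allylic alcohol under buffered conditions should give the cross-conjugated dienone without E/Z isomerisation or allylic transposition.

Step 5
Reactants: 8 cross-conjugated dienone
Product: 10 B-nor ketone (trans-fused 2,3a,7,7-tetramethyl-3-[2-(triisopropylsilyloxy)ethyl]octahydro-1H-inden-1-one; 5α-H, and 8-Me, 9-chain and 10-Me all β), via triethylsilyl enol ether 9 (not isolated)
Conditions: confined chiral imidodiphosphorimidate acid (IDPi, 5 mol %, the enantiomer that delivers 10), Et3SiH (1.5 equiv), toluene, −60 → −20 °C; then 1 M HCl, THF, 0 °C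
Reagents that add atoms: none
Why: Proposed new method: the chiral acid is silylated by Et3SiH to a silylium ion pair that O-silylates 8, and the 3-silyloxypentadienyl cation closes by conrotatory 4π electrocyclisation (C9–C10 bond); C-1 of the ring and the C-11 chain are both outside substituents of the termini and end up trans, which places the side chain cis to the C-10 methyl, while the confined chiral anion selects the sense of conrotation (absolute configuration). The silyloxyallyl cation is then reduced by Et3SiH at the less hindered terminus C-8 (anti to the side chain), which regenerates the silylium catalyst, and hydrolysis protonates C-5 of 9 from the α face, away from the axial methyls on C-10 and C-4, to give the trans ring fusion. Closest known reaction types: the Lewis acid/silane reductive Nazarov cyclisation (racemic) and the confined chiral Brønsted acid-catalysed Nazarov cyclisation of simple divinyl ketones.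

Step 6
Reactants: 10 B-nor ketone
Product: 12 trimethylsilyl enol ether (C6=C8 double bond), via lithium enolate 11 (not isolated)
Conditions: LDA, TMSCl (in situ quench), THF, −78 °C
Reagents that add atoms: chlorotrimethylsilane, C[Si](C)(C)Cl
Why: Kinetic deprotonation should take the exposed C-8 hydrogen, because the C-5 hydrogen lies between two quaternary carbons and a C5=C6 enolate would suffer A(1,3) strain with the equatorial C-4 methyl; the ring-fusion centre is therefore not touched.

Step 7
Reactants: 12 trimethylsilyl enol ether
Product: 13 cyclopropyl silyl ether (C-7 methylene bridging C-6 and C-8 on the α face; OTMS and 8-Me β)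
Conditions: Et2Zn, CH2I2, CH2Cl2, 0 °C → rt
Reagents that add atoms: diiodomethane, ICI
Why: Simmons–Smith cyclopropanation of the electron-rich tetrasubstituted silyl enol ether, expected from the α face opposite the C-10 methyl and the C-9 chain; both cyclopropane stereocentres are transient.

Step 8
Reactants: 13 cyclopropyl silyl ether
Product: 15 8α-hydroxy-12-(triisopropylsilyloxy)-13,14,15,16-tetranorlabdan-6-one, via 8α-hydroperoxide 14 (not isolated)
Conditions: VO(acac)2 (5 mol %), O2 (1 atm), EtOH, 0 °C → rt; then PPh3
Reagents that add atoms: dioxygen, O=O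
Why: One-electron oxidation of the silyloxycyclopropane (with ethanolysis of the O–Si bond) gives the C-6 alkoxyl radical, which undergoes β-scission of the internal C6–C8 bond, so that the five-membered B-nor ring becomes ring B with a C-6 ketone and a tertiary radical at C-8; this radical is captured by O2 and the hydroperoxide 14 is reduced by PPh3. The closest known reaction types are the Fe(III)-mediated ring expansion of 1-silyloxybicyclo[n.1.0]alkanes and the metal-catalysed aerobic opening of cyclopropanols and their silyl ethers to β-hydroperoxy and β-hydroxy ketones. No ring is closed: ring B arises by cleavage of the zero-atom bridge of the bicycle, a one-carbon ring expansion. The only new stereocentre, C-8, is set by approach of O2 to the planar radical from the α face, opposite the axial C-10 methyl, which places oxygen equatorial and the C-8 methyl axial as in the target; C-5, C-9 and C-10 are not touched, and the cyclopropane stereocentres disappear, so the facial course of step 7 does not matter. The step needs scission of the internal and not the external (C6–C7) cyclopropane bond, which is secured by formation of a tertiary instead of a primary radical and by relief of bicyclic strain. The neutral conditions should avoid dehydration or retro-aldol cleavage of the β-hydroxy ketone.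

Step 9
Reactants: 15 β-hydroxy ketone
Product: 16 12-(triisopropylsilyloxy)-13,14,15,16-tetranorlabdane-6α,8α-diol
Conditions: Li, NH3(l), THF, t-BuOH, −78 °C; then NH4Cl
Reagents that add atoms: none
Why: Dissolving-metal reduction proceeds through the ketyl and carbanion and should give the thermodynamically favoured equatorial 6α-alcohol (hydride reagents would attack from the α face and give the axial 6β-epimer); low temperature and a proton source suppress retro-aldol cleavage.

Step 10
Reactants: 16 6α,8α-diol; 17 angelic acid ((Z)-2-methylbut-2-enoic acid)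
Product: 19 8α-hydroxy-12-(triisopropylsilyloxy)-13,14,15,16-tetranorlabdan-6α-yl angelate, via mixed anhydride 18 (not isolated)
Conditions: 17, 2,4,6-trichlorobenzoyl chloride, Et3N, toluene, rt; then 16, 80 °C
Reagents that add atoms: none
Why: Yamaguchi esterification: the secondary 6α-hydroxyl attacks the less hindered angeloyl carbonyl of the mixed anhydride while the tertiary 8-hydroxyl does not react, and leaving out nucleophilic catalysts should prevent isomerisation of the Z ester to the tiglate.

Step 11
Reactants: 19 silyl ether angelate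
Product: 20 8α,12-dihydroxy-13,14,15,16-tetranorlabdan-6α-yl angelate
Conditions: HF·pyridine, pyridine, THF, 0 °C → rt
Reagents that add atoms: none
Why: Buffered fluoride cleavage of the primary silyl ether leaves the angelate and the tertiary alcohol untouched.

Step 12
Reactants: 20 primary alcohol
Product: 21 8α-hydroxy-12-oxo-13,14,15,16-tetranorlabdan-6α-yl angelate (aldehyde, in equilibrium with its 8,12-lactol)
Conditions: DMP, pyridine, CH2Cl2, 0 °C → rt
Reagents that add atoms: none
Why: Periodinane oxidation of the only oxidisable alcohol; the five-membered lactol formed with the 8-hydroxyl reacts through its open form in step 13.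

Step 13
Reactants: 21 hydroxy aldehyde; 22 2-(triphenylphosphoranylidene)propanal
Product: 23 (12E)-6α-angeloyloxy-8α-hydroxy-15-norlabd-12-en-14-al
Conditions: toluene, 90 °C
Reagents that add atoms: none
Why: Wittig reaction of a stabilised ylide with the aldehyde under neutral conditions should give the (E)-trisubstituted enal (C12=C13).

Step 14
Reactants: 23 (E)-enal
Product: 24 (12E)-8α-hydroxylabda-12,14-dien-6α-yl angelate (target)
Conditions: Ph3PCH3Br, KHMDS, THF, 0 °C; then 23, −78 → 0 °C
Reagents that add atoms: methyltriphenylphosphonium bromide, C[P+](c1ccccc1)(c1ccccc1)c1ccccc1.[Br-]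
Why: Wittig methylenation of the aldehyde completes the 1,3-diene with retention of the C12=C13 geometry; the hindered ester should be inert to the non-stabilised ylide at low temperature.

**Compound list**

1 | pent-3-yn-1-ol | CC#CCCO | starting material
2 | triisopropyl(pent-3-yn-1-yloxy)silane | CC#CCCO[Si](C(C)C)(C(C)C)C(C)C | intermediate
3 | chlorobis(cyclopentadienyl)[(E)-5-(triisopropylsilyloxy)pent-2-en-2-yl]zirconium | Cl[Zr](C1C=CC=C1)(C1C=CC=C1)/C(C)=C/CCO[Si](C(C)C)(C(C)C)C(C)C | intermediate
4 | (E)-(4-iodopent-3-en-1-yloxy)triisopropylsilane | I/C(C)=C/CCO[Si](C(C)C)(C(C)C)C(C)C | intermediate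
5 | β-cyclocitral | CC1=C(C=O)C(C)(C)CCC1 | starting material
6 | [(Z)-5-(triisopropylsilyloxy)pent-2-en-2-yl]lithium | [Li]/C(C)=C/CCO[Si](C(C)C)(C(C)C)C(C)C | intermediate
7 | (E)-2-methyl-5-(triisopropylsilyloxy)-1-(2,6,6-trimethylcyclohex-1-en-1-yl)pent-2-en-1-ol (racemic carbinol) | CC1=C(C(O)/C(C)=C/CCO[Si](C(C)C)(C(C)C)C(C)C)C(C)(C)CCC1 | intermediate
8 | (E)-2-methyl-5-(triisopropylsilyloxy)-1-(2,6,6-trimethylcyclohex-1-en-1-yl)pent-2-en-1-one | CC1=C(C(=O)/C(C)=C/CCO[Si](C(C)C)(C(C)C)C(C)C)C(C)(C)CCC1 | intermediate
9 | triethylsilyl enol ether (C5=C6) of the B-nor ketone; 8β-Me, 9β-chain, 10β-Me | CC(C)[Si](OCC[C@@H]1[C@@]2(C)CCCC(C)(C)C2=C(O[Si](CC)(CC)CC)[C@@H]1C)(C(C)C)C(C)C | intermediate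
10 | B-nor ketone: trans-fused 2,3a,7,7-tetramethyl-3-[2-(triisopropylsilyloxy)ethyl]octahydro-1H-inden-1-one (5α-H; 8-Me, 9-chain, 10-Me all β) | CC(C)[Si](OCC[C@@H]1[C@@]2(C)CCCC(C)(C)[C@@H]2C(=O)[C@@H]1C)(C(C)C)C(C)C | intermediate
11 | lithium enolate (C6=C8) of 10 | CC(C)[Si](OCC[C@@H]1[C@@]2(C)CCCC(C)(C)[C@@H]2C(O[Li])=C1C)(C(C)C)C(C)C | intermediate
12 | trimethylsilyl enol ether (C6=C8) of 10 | CC(C)[Si](OCC[C@@H]1[C@@]2(C)CCCC(C)(C)[C@@H]2C(O[Si](C)(C)C)=C1C)(C(C)C)C(C)C | intermediate
13 | cyclopropyl silyl ether (C-7 bridging C-6 and C-8 on the α face; OTMS and 8-Me β) | CC(C)[Si](OCC[C@@H]1[C@@]2(C)CCCC(C)(C)[C@@H]2[C@@]3(O[Si](C)(C)C)C[C@@]13C)(C(C)C)C(C)C | intermediate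
14 | 8α-hydroperoxy-12-(triisopropylsilyloxy)-13,14,15,16-tetranorlabdan-6-one | CC(C)[Si](OCC[C@@H]1[C@@]2(C)CCCC(C)(C)[C@@H]2C(=O)C[C@@]1(C)OO)(C(C)C)C(C)C | intermediate
15 | 8α-hydroxy-12-(triisopropylsilyloxy)-13,14,15,16-tetranorlabdan-6-one | CC(C)[Si](OCC[C@@H]1[C@@]2(C)CCCC(C)(C)[C@@H]2C(=O)C[C@@]1(C)O)(C(C)C)C(C)C | intermediate
16 | 12-(triisopropylsilyloxy)-13,14,15,16-tetranorlabdane-6α,8α-diol | CC(C)[Si](OCC[C@@H]1[C@@]2(C)CCCC(C)(C)[C@@H]2[C@@H](O)C[C@@]1(C)O)(C(C)C)C(C)C | intermediate
17 | angelic acid | C/C=C(/C)C(=O)O | starting material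
18 | angelic 2,4,6-trichlorobenzoic anhydride | C/C=C(/C)C(=O)OC(=O)c1c(Cl)cc(Cl)cc1Cl | intermediate
19 | 8α-hydroxy-12-(triisopropylsilyloxy)-13,14,15,16-tetranorlabdan-6α-yl angelate | CC(C)[Si](OCC[C@@H]1[C@@]2(C)CCCC(C)(C)[C@@H]2[C@@H](OC(=O)/C(C)=C\C)C[C@@]1(C)O)(C(C)C)C(C)C | intermediate
20 | 8α,12-dihydroxy-13,14,15,16-tetranorlabdan-6α-yl angelate | OCC[C@@H]1[C@@]2(C)CCCC(C)(C)[C@@H]2[C@@H](OC(=O)/C(C)=C\C)C[C@@]1(C)O | intermediate
21 | 8α-hydroxy-12-oxo-13,14,15,16-tetranorlabdan-6α-yl angelate (open form of the 8,12-lactol) | O=CC[C@@H]1[C@@]2(C)CCCC(C)(C)[C@@H]2[C@@H](OC(=O)/C(C)=C\C)C[C@@]1(C)O | intermediate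
22 | 2-(triphenylphosphoranylidene)propanal | CC(C=O)=P(c1ccccc1)(c1ccccc1)c1ccccc1 | starting material
23 | (12E)-6α-angeloyloxy-8α-hydroxy-15-norlabd-12-en-14-al | O=C/C(C)=C/C[C@@H]1[C@@]2(C)CCCC(C)(C)[C@@H]2[C@@H](OC(=O)/C(C)=C\C)C[C@@]1(C)O | intermediate
24 | (12E)-8α-hydroxylabda-12,14-dien-6α-yl angelate | C=C/C(C)=C/C[C@@H]1[C@@]2(C)CCCC(C)(C)[C@@H]2[C@@H](OC(=O)/C(C)=C\C)C[C@@]1(C)O | target

**Step count and risks**

Total step count: 14. Longest linear sequence: 14 steps (1 → 24); β-cyclocitral 5, angelic acid 17 and ylide 22 enter at steps 3, 10 and 13.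

Steps most likely to fail:

1. Step 5 (Proposed new method). The electrocyclisation of the twisted, hindered dienone may be too slow, so that silylium-mediated 1,2- or conjugate hydrosilylation of 8 wins. The chiral anion may give poor torquoselectivity, and E/Z isomerisation of the acyclic enone before ring closure would erode the C-9/C-10 relationship. Fallback: from 8 the cyclisation is run without chiral control under the established Lewis acid/silane conditions (BF3·OEt2, Et3SiH, CH2Cl2, −78 → 0 °C, same hydrolysis). This gives the racemate, that is 10 together with its mirror image, ent-B-nor ketone F1. The enantiomers are separated by preparative chromatography on a chiral stationary phase and the route is rejoined at 10.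

2. Step 8 (key step). The alkoxyl radical may cleave the external cyclopropane bond, O2 may be captured from the β face, the tertiary peroxyl radical may fragment, or a cis ring fusion carried over from step 5 may persist, since C-5 cannot be equilibrated once the base-sensitive β-hydroxy ketone exists. Fallback: from 13, FeCl3 in DMF at 0 °C opens the same internal bond with chlorine transfer to the ring-expanded β-chloro ketone F2. NaOAc in MeOH at reflux eliminates HCl to the 7-en-6-one F3 and at the same time equilibrates C-5 to the trans-decalin. Alkaline H2O2 (MeOH, 0 °C) epoxidises from the α face to the 7α,8α-epoxy ketone F4, and SmI2 (THF/MeOH, −78 °C) cleaves the C7–O bond with retention at C-8, which returns to the route at 15.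

3. Step 9. Thermodynamic control at C-6 may be incomplete (protonation giving the axial 6β-alcohol), or the basic medium may cause retro-aldol opening or dehydration of the β-hydroxy ketone. Fallback: from 15, NaBH4 in MeOH at 0 °C gives by α-face attack the axial alcohol, 6β,8α-diol F5. A neutral ruthenium hydrogen-transfer catalyst (toluene, 80–100 °C) then epimerises the secondary carbinol by reversible dehydrogenation–hydrogenation towards the equatorial alcohol, which returns to the route at 16.

Further compounds
F1 | step 5 | ent-B-nor ketone (mirror image of 10) | CC(C)[Si](OCC[C@H]1[C@]2(C)CCCC(C)(C)[C@H]2C(=O)[C@H]1C)(C(C)C)C(C)C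
F2 | step 8 | 8α-chloro-12-(triisopropylsilyloxy)-13,14,15,16-tetranorlabdan-6-one | CC(C)[Si](OCC[C@@H]1[C@@]2(C)CCCC(C)(C)[C@@H]2C(=O)C[C@@]1(C)Cl)(C(C)C)C(C)C
F3 | step 8 | 12-(triisopropylsilyloxy)-13,14,15,16-tetranorlabd-7-en-6-one | CC(C)[Si](OCC[C@@H]1[C@@]2(C)CCCC(C)(C)[C@@H]2C(=O)C=C1C)(C(C)C)C(C)C
F4 | step 8 | 7α,8α-epoxy-12-(triisopropylsilyloxy)-13,14,15,16-tetranorlabdan-6-one | CC(C)[Si](OCC[C@@H]1[C@@]2(C)CCCC(C)(C)[C@@H]2C(=O)[C@H]3O[C@@]13C)(C(C)C)C(C)C
F5 | step 9 | 12-(triisopropylsilyloxy)-13,14,15,16-tetranorlabdane-6β,8α-diol | CC(C)[Si](OCC[C@@H]1[C@@]2(C)CCCC(C)(C)[C@@H]2[C@H](O)C[C@@]1(C)O)(C(C)C)C(C)C
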